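Atom labels follow the decalin numbering of the target: ring A is C1–C5 plus C10, ring B is C5–C10, C11 is the OCH2 carbon on C9, the hydroxyl is on C3 and the alkene is C7=C8.
Retrosynthesis: cut the aryl ether at C11–O (scopoletin), open ring A at C1–C2 (metathesis of two vinyl groups, the C1 vinyl coming from a carboxyl), cut C9–C10 of ring B, then take the resulting lactone apart at C5=C10 (intramolecular olefination) and C6–C7 (aldol).
Enabling feature: C9 and C10 are neighbours, their bond is allylic to C7=C8, and C10 carries C1, which can be a carboxyl. Tying that carboxyl to an oxygen on C7 gives a δ-lactone (C1, O, C7, C6, C5, C10) with the C8=C9 alkenyl group on C7, the substrate of a ring-contracting ester enolate Claisen rearrangement.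
Forward order: D-pantolactone gives the C2–C6 methyl ketone and prenol the C7–C9/C11 enal. Aldol and olefination build the lactone, conjugate reduction and methylation complete it, the Claisen contraction closes ring B, metathesis closes ring A, and the coumarin is attached last.
Stereochemistry: C3 comes unchanged from D-pantolactone. C7 is set by the chiral boron enolate, C5 by hydride delivery anti to the C7 substituent, and C9 and C10 by transfer from C7 and C5 through the boat transition state of the E-alkenyl lactone.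
Key step: step 15

Remark (assumption): (+)-Ipc2BCl (Ipc = isopinocampheyl, from (−)-α-pinene) is taken to direct a methyl ketone enolate to the si face of the enal, giving 7S; if the sense were the reverse, its enantiomer would be used in step 10 and nothing else would change.

Step 1
Reactants: 1 D-(−)-pantolactone
Product: 2 (R)-3-(tert-butyldimethylsilyloxy)-4,4-dimethyldihydrofuran-2(3H)-one
Conditions: TBSCl, imidazole, DMF, rt
Reagents that add atoms: tert-butyldimethylsilyl chloride, CC(C)(C)[Si](C)(C)Cl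
Why: Routine silyl ether formation on the secondary α-hydroxy lactone, which touches no stereocentre and installs the C3 protecting group that is kept to the last step.

Step 2
Reactants: 2 silyl ether of pantolactone
Product: 3 (3R)-3-(tert-butyldimethylsilyloxy)-4,4-dimethyltetrahydrofuran-2-ol (lactol; both anomers)
Conditions: i-Bu2AlH, CH2Cl2, −78 °C
Reagents that add atoms: none
Why: Partial reduction of a lactone to the lactol, in which the tetrahedral aluminium hemiacetal should persist at −78 °C until work-up.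

Step 3
Reactants: 3 lactol
Product: 5 (S)-3-(tert-butyldimethylsilyloxy)-2,2-dimethylpent-4-en-1-ol, via hydroxy aldehyde 4 (not isolated)
Conditions: Ph3PCH3Br, n-BuLi, THF, 0 °C → rt
Reagents that add atoms: methyltriphenylphosphonium bromide, C[P+](c1ccccc1)(c1ccccc1)c1ccccc1.[Br-]
Why: Wittig methylenation of the open-chain aldehyde tautomer of the lactol; the α-silyloxy centre sits next to a quaternary carbon, which should slow enolisation, and the lithium alkoxide at or below room temperature should not provoke silyl migration.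

Step 4
Reactants: 5 alkenol
Product: 6 (S)-3-(tert-butyldimethylsilyloxy)-2,2-dimethylpent-4-enal
Conditions: Dess–Martin periodinane, NaHCO3, CH2Cl2, rt
Reagents that add atoms: none
Why: Dess–Martin oxidation of a neopentyl primary alcohol to an aldehyde that has no α-hydrogen, under buffered conditions that spare the silyl ether and the alkene.

Step 5
Reactants: 6 aldehyde
Product: 7 (4S)-4-(tert-butyldimethylsilyloxy)-3,3-dimethylhex-5-en-2-ol (both C2 epimers)
Conditions: MeMgBr, THF, −78 → 0 °C
Reagents that add atoms: methylmagnesium bromide, C[Mg]Br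
Why: Grignard addition to the aldehyde, where the new carbinol centre need not be controlled because it is oxidised in step 6.

Step 6
Reactants: 7 secondary alcohol
Product: 8 (S)-4-(tert-butyldimethylsilyloxy)-3,3-dimethylhex-5-en-2-one
Conditions: Dess–Martin periodinane, NaHCO3, CH2Cl2, rt
Reagents that add atoms: none
Why: Dess–Martin oxidation to the methyl ketone, which can enolise only toward its methyl group (the future C6).

Step 7
Reactants: 9 3-methylbut-2-en-1-ol
Product: 10 1-methoxy-4-{[(3-methylbut-2-en-1-yl)oxy]methyl}benzene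
Conditions: NaH, 4-MeOC6H4CH2Cl, n-Bu4NI (cat.), THF/DMF, 0 °C → rt
Reagents that add atoms: 4-methoxybenzyl chloride, COc1ccc(CCl)cc1
Why: Williamson etherification of the primary allylic alkoxide under iodide catalysis.

Step 8
Reactants: 10 prenyl 4-methoxybenzyl ether
Product: 11 (E)-4-(4-methoxybenzyloxy)-2-methylbut-2-en-1-ol
Conditions: SeO2 (cat.), t-BuOOH, salicylic acid (cat.), CH2Cl2, rt
Reagents that add atoms: tert-butyl hydroperoxide, CC(C)(C)OO (terminal source of the new oxygen, relayed by selenium dioxide, O=[Se]=O)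
Why: Selenium dioxide allylic oxidation (ene reaction, then [2,3]-shift), which on a trisubstituted alkene hydroxylates the methyl group trans to the chain and so fixes the E geometry of the future C8=C9 bond.

Step 9
Reactants: 11 allylic alcohol
Product: 12 (E)-4-(4-methoxybenzyloxy)-2-methylbut-2-enal
Conditions: MnO2, CH2Cl2, rt
Reagents that add atoms: none
Why: MnO2 oxidation of a primary allylic alcohol to the enal, with no change to the ether or the double bond geometry.

Step 10
Reactants: 8 methyl ketone; 12 enal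
Product: 15 (3S,7S,8E)-3-(tert-butyldimethylsilyloxy)-7-hydroxy-10-(4-methoxybenzyloxy)-4,4,8-trimethyldeca-1,8-dien-5-one, via enol borinate 13 (not isolated), via boron aldolate 14 (not isolated)
Conditions: (+)-Ipc2BCl, Et3N, Et2O, 0 °C; 12, −78 → −20 °C; H2O2, MeOH, pH 7 buffer, 0 °C
Reagents that add atoms: none
Why: Boron-mediated aldol addition of a methyl ketone through a chiral diisopinocampheylboron enolate, whose ligands should direct attack to the si face of the enal and set C7 as S, while the C3 silyl ether exerts little 1,5-induction of its own and the minor C7 epimer is a diastereomer that chromatography can remove.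

Step 11
Reactants: 15 aldol; 16 2-(diethoxyphosphoryl)acetic acid
Product: 17 7-O-[2-(diethoxyphosphoryl)acetyl] ester of 15
Conditions: DCC, DMAP (cat.), CH2Cl2, 0 °C → rt
Reagents that add atoms: none
Why: Steglich esterification of the secondary allylic alcohol under near-neutral conditions that should not trigger β-elimination of the aldol.

Step 12
Reactants: 17 phosphonoacetate
Product: 18 (S)-4-[(S)-3-(tert-butyldimethylsilyloxy)-2-methylpent-4-en-2-yl]-6-[(E)-4-(4-methoxybenzyloxy)but-2-en-2-yl]-5,6-dihydro-2H-pyran-2-one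
Conditions: LiCl, DBU, MeCN, 0 °C → rt
Reagents that add atoms: none
Why: Intramolecular Horner–Wadsworth–Emmons olefination under mild LiCl/amine conditions, in which the tether delivers the phosphonate anion to the hindered C5 ketone in a six-membered mode and can only give the ring alkene C5=C10.

Step 13
Reactants: 18 unsaturated lactone
Product: 19 (4S,6S)-4-[(S)-3-(tert-butyldimethylsilyloxy)-2-methylpent-4-en-2-yl]-6-[(E)-4-(4-methoxybenzyloxy)but-2-en-2-yl]tetrahydro-2H-pyran-2-one (4,6-cis)
Conditions: Cu(OAc)2·H2O (cat.), 1,2-(Ph2P)2C6H4 (cat.), (HMe2Si)2O, t-BuOH, PhMe, rt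
Reagents that add atoms: none
Why: Conjugate reduction by bisphosphine-ligated CuH, which is active on β,β-disubstituted acceptors and ignores isolated alkenes; hydride should add to C5 anti to the pseudoequatorial C7 alkenyl group (axial attack on the half-chair), which places the C5 side chain cis to it.

Step 14
Reactants: 19 cis lactone
Product: 21 (3R,4S,6S)-3-methyl lactone (3,4-trans; 4,6-cis), via lithium enolate 20 (not isolated)
Conditions: LiN(i-Pr)2, THF, −78 °C; MeI, DMPU, −78 → −40 °C
Reagents that add atoms: iodomethane, CI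
Why: Alkylation of the lactone lithium enolate, expected to occur anti to the bulky C5 substituent, although the C10 configuration made here is erased in step 15.

Step 15
Reactants: 21 methyl lactone
Product: 25 (1R,2S,6R)-6-[(S)-3-(tert-butyldimethylsilyloxy)-2-methylpent-4-en-2-yl]-2-[(4-methoxybenzyloxy)methyl]-1,3-dimethylcyclohex-3-ene-1-carboxylic acid, via lithium enolate 22 (not isolated), via silyl ketene acetal 23 (not isolated), via trimethylsilyl ester 24 (not isolated)
Conditions: LiN(i-Pr)2, THF, −78 °C; Me3SiCl/Et3N, −78 → 0 °C; PhMe, 110 °C; 1 M HCl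
Reagents that add atoms: chlorotrimethylsilane, C[Si](C)(C)Cl (its silyl group is carried by 23 and 24 and is lost on hydrolysis to 25)
Why: Deprotonation at C10 and O-silylation give the cyclic silyl ketene acetal 23, whose enol geometry is fixed by the ring; on heating it undergoes a concerted [3,3]-sigmatropic shift in which C9–C10 forms while C7–O breaks and the double bond moves to C7=C8, and hydrolysis of silyl ester 24 frees the C1 acid. The closest known reaction type is the Ireland–Claisen ring contraction of 6-alkenyl δ-lactones to cyclohexene carboxylic acids and of 6-alkenyl dioxanones to dihydropyrans. Ring B closes as the six-membered carbocycle C10–C5–C6–C7=C8–C9 by bonding the exocyclic alkene terminus C9 to the endocyclic enol carbon C10, which is possible only through a boat transition state resembling a bicyclo[2.2.2]octadiene because the alkenyl group has to bridge the lactone. C10 is controlled by the lactone face that carries the alkenyl group: in the new carbocycle C1 and H5 lie on one face and the C10 methyl and the C5 side chain on the other, so H5 is trans to the methyl; C9 is controlled by the E geometry, which puts C11 on the outside of the boat and therefore anti to the C10 methyl. The step needs only the cis relation of the C5 and C7 substituents (from step 13) and the E olefin (from step 8), both already in the substrate, and the fully substituted C10 favours silylation on oxygen over carbon.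

Step 16
Reactants: 25 ring B acid
Product: 26 [(1R,2S,6S)-6-[(S)-3-(tert-butyldimethylsilyloxy)-2-methylpent-4-en-2-yl]-2-[(4-methoxybenzyloxy)methyl]-1,3-dimethylcyclohex-3-en-1-yl]methanol
Conditions: LiAlH4, THF, 0 °C → reflux
Reagents that add atoms: none
Why: LiAlH4 reduction of the hindered carboxylic acid to the primary alcohol, with silyl ether, benzyl-type ether and alkenes inert.

Step 17
Reactants: 26 alcohol
Product: 27 (1R,2S,6R)-6-[(S)-3-(tert-butyldimethylsilyloxy)-2-methylpent-4-en-2-yl]-2-[(4-methoxybenzyloxy)methyl]-1,3-dimethylcyclohex-3-ene-1-carbaldehyde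
Conditions: Dess–Martin periodinane, NaHCO3, CH2Cl2, rt
Reagents that add atoms: none
Why: Dess–Martin oxidation to a neopentyl aldehyde that has no α-hydrogen and therefore cannot epimerise.

Step 18
Reactants: 27 aldehyde
Product: 28 (4S,5R,6S)-4-[(S)-3-(tert-butyldimethylsilyloxy)-2-methylpent-4-en-2-yl]-6-[(4-methoxybenzyloxy)methyl]-1,5-dimethyl-5-vinylcyclohex-1-ene
Conditions: Ph3PCH3Br, KOt-Bu, THF, 0 °C → rt
Reagents that add atoms: methyltriphenylphosphonium bromide, C[P+](c1ccccc1)(c1ccccc1)c1ccccc1.[Br-]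
Why: Wittig methylenation with the small unstabilised ylide Ph3P=CH2, which reaches neopentyl aldehydes and turns C1 into the second vinyl group.

Step 19
Reactants: 28 triene
Product: 29 (1S,4aS,6S,8aR)-6-(tert-butyldimethylsilyloxy)-1-[(4-methoxybenzyloxy)methyl]-2,5,5,8a-tetramethyl-1,4,4a,5,6,8a-hexahydronaphthalene
Conditions: second-generation Grubbs catalyst (H2IMes)(PCy3)Cl2Ru=CHPh (cat.), PhMe, 80 °C
Reagents that add atoms: none
Why: Ring-closing olefin metathesis of the two monosubstituted vinyl groups, which sit trans-diequatorial on ring B and should close ring A as a trans-fused cyclohexene with loss of ethylene, the trisubstituted C7=C8 alkene staying out.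

Step 20
Reactants: 29 diene
Product: 30 (1S,4aS,6S,8aR)-6-(tert-butyldimethylsilyloxy)-1-[(4-methoxybenzyloxy)methyl]-2,5,5,8a-tetramethyl-1,4,4a,5,6,7,8,8a-octahydronaphthalene
Conditions: TsNHNH2, NaOAc, DME/H2O, reflux
Reagents that add atoms: none
Why: Diimide reduction (syn transfer of H2 from HN=NH), which discriminates by substitution and should saturate the cis-disubstituted C1=C2 alkene before the trisubstituted C7=C8 alkene while leaving the benzyl-type ether untouched.

Step 21
Reactants: 30 monoene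
Product: 31 [(1S,4aS,6S,8aR)-6-(tert-butyldimethylsilyloxy)-2,5,5,8a-tetramethyl-1,4,4a,5,6,7,8,8a-octahydronaphthalen-1-yl]methanol
Conditions: DDQ, CH2Cl2/pH 7 buffer, 0 °C
Reagents that add atoms: none
Why: Oxidative cleavage of the 4-methoxybenzyl ether by DDQ (hydride abstraction, then hydrolysis of the oxocarbenium ion), orthogonal to the silyl ether.

Step 22
Reactants: 31 C11 alcohol; 32 scopoletin
Product: 33 7-{[(1S,4aS,6S,8aR)-6-(tert-butyldimethylsilyloxy)-2,5,5,8a-tetramethyl-1,4,4a,5,6,7,8,8a-octahydronaphthalen-1-yl]methoxy}-6-methoxy-2H-chromen-2-one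
Conditions: PPh3, DIAD, THF, 0 °C → rt
Reagents that add atoms: none
Why: Mitsunobu etherification of the primary alcohol with the acidic 7-hydroxyl of scopoletin, forming the C11–O bond at a carbon that is not a stereocentre.

Step 23
Reactants: 33 silyl ether
Product: 34 CNP0218138.1
Conditions: aq. HF, MeCN, rt
Reagents that add atoms: none
Why: Fluoride-driven desilylation of the hindered secondary silyl ether under conditions that coumarin lactones, aryl ethers and trisubstituted alkenes tolerate.

Compound list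
1 | D-(−)-pantolactone, (R)-3-hydroxy-4,4-dimethyldihydrofuran-2(3H)-one | CC1(C)COC(=O)[C@@H]1O | starting material
2 | (R)-3-(tert-butyldimethylsilyloxy)-4,4-dimethyldihydrofuran-2(3H)-one | CC1(C)COC(=O)[C@@H]1O[Si](C)(C)C(C)(C)C | intermediate
3 | (3R)-3-(tert-butyldimethylsilyloxy)-4,4-dimethyltetrahydrofuran-2-ol (lactol, both anomers) | CC1(C)COC(O)[C@@H]1O[Si](C)(C)C(C)(C)C | intermediate
4 | (R)-2-(tert-butyldimethylsilyloxy)-4-hydroxy-3,3-dimethylbutanal (open form of 3, not isolated) | O=C[C@H](O[Si](C)(C)C(C)(C)C)C(C)(C)CO | intermediate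
5 | (S)-3-(tert-butyldimethylsilyloxy)-2,2-dimethylpent-4-en-1-ol | C=C[C@H](O[Si](C)(C)C(C)(C)C)C(C)(C)CO | intermediate
6 | (S)-3-(tert-butyldimethylsilyloxy)-2,2-dimethylpent-4-enal | C=C[C@H](O[Si](C)(C)C(C)(C)C)C(C)(C)C=O | intermediate
7 | (4S)-4-(tert-butyldimethylsilyloxy)-3,3-dimethylhex-5-en-2-ol (both C2 epimers) | C=C[C@H](O[Si](C)(C)C(C)(C)C)C(C)(C)C(C)O | intermediate
8 | (S)-4-(tert-butyldimethylsilyloxy)-3,3-dimethylhex-5-en-2-one | C=C[C@H](O[Si](C)(C)C(C)(C)C)C(C)(C)C(C)=O | intermediate
9 | 3-methylbut-2-en-1-ol (prenol) | CC(C)=CCO | starting material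
10 | 1-methoxy-4-{[(3-methylbut-2-en-1-yl)oxy]methyl}benzene | CC(C)=CCOCc1ccc(OC)cc1 | intermediate
11 | (E)-4-(4-methoxybenzyloxy)-2-methylbut-2-en-1-ol | OC/C(C)=C/COCc1ccc(OC)cc1 | intermediate
12 | (E)-4-(4-methoxybenzyloxy)-2-methylbut-2-enal | O=C/C(C)=C/COCc1ccc(OC)cc1 | intermediate
13 | bis[(+)-isopinocampheyl]boron enolate of 8 (not isolated) | C=C(OB([C@H]1C[C@H]2C[C@@H]([C@@H]1C)C2(C)C)[C@H]1C[C@H]2C[C@@H]([C@@H]1C)C2(C)C)C(C)(C)[C@@H](O[Si](C)(C)C(C)(C)C)C=C | intermediate
14 | bis[(+)-isopinocampheyl]borinate of 15 at O7 (not isolated) | C=C[C@H](O[Si](C)(C)C(C)(C)C)C(C)(C)C(=O)C[C@H](OB([C@H]1C[C@H]2C[C@@H]([C@@H]1C)C2(C)C)[C@H]1C[C@H]2C[C@@H]([C@@H]1C)C2(C)C)/C(C)=C/COCc1ccc(OC)cc1 | intermediate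
15 | (3S,7S,8E)-3-(tert-butyldimethylsilyloxy)-7-hydroxy-10-(4-methoxybenzyloxy)-4,4,8-trimethyldeca-1,8-dien-5-one | C=C[C@H](O[Si](C)(C)C(C)(C)C)C(C)(C)C(=O)C[C@H](O)/C(C)=C/COCc1ccc(OC)cc1 | intermediate
16 | 2-(diethoxyphosphoryl)acetic acid | CCOP(=O)(CC(=O)O)OCC | starting material
17 | 7-O-[2-(diethoxyphosphoryl)acetyl] ester of 15 | C=C[C@H](O[Si](C)(C)C(C)(C)C)C(C)(C)C(=O)C[C@H](OC(=O)CP(=O)(OCC)OCC)/C(C)=C/COCc1ccc(OC)cc1 | intermediate
18 | (S)-4-[(S)-3-(tert-butyldimethylsilyloxy)-2-methylpent-4-en-2-yl]-6-[(E)-4-(4-methoxybenzyloxy)but-2-en-2-yl]-5,6-dihydro-2H-pyran-2-one | O=C1O[C@H](/C(C)=C/COCc2ccc(OC)cc2)CC(C(C)(C)[C@@H](O[Si](C)(C)C(C)(C)C)C=C)=C1 | intermediate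
19 | (4S,6S)-4-[(S)-3-(tert-butyldimethylsilyloxy)-2-methylpent-4-en-2-yl]-6-[(E)-4-(4-methoxybenzyloxy)but-2-en-2-yl]tetrahydro-2H-pyran-2-one (4,6-cis) | O=C1O[C@H](/C(C)=C/COCc2ccc(OC)cc2)C[C@H](C(C)(C)[C@@H](O[Si](C)(C)C(C)(C)C)C=C)C1 | intermediate
20 | lithium enolate of 19 (not isolated) | [Li]OC1=C[C@@H](C(C)(C)[C@@H](O[Si](C)(C)C(C)(C)C)C=C)C[C@@H](/C(C)=C/COCc2ccc(OC)cc2)O1 | intermediate
21 | (3R,4S,6S)-4-[(S)-3-(tert-butyldimethylsilyloxy)-2-methylpent-4-en-2-yl]-6-[(E)-4-(4-methoxybenzyloxy)but-2-en-2-yl]-3-methyltetrahydro-2H-pyran-2-one | O=C1O[C@H](/C(C)=C/COCc2ccc(OC)cc2)C[C@H](C(C)(C)[C@@H](O[Si](C)(C)C(C)(C)C)C=C)[C@H]1C | intermediate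
22 | lithium enolate of 21 (not isolated) | [Li]OC1=C(C)[C@@H](C(C)(C)[C@@H](O[Si](C)(C)C(C)(C)C)C=C)C[C@@H](/C(C)=C/COCc2ccc(OC)cc2)O1 | intermediate
23 | trimethylsilyl ketene acetal of 21: 2,4-cis-2-alkenyl-4-alkyl-5-methyl-6-(trimethylsilyloxy)-3,4-dihydro-2H-pyran (not isolated) | C[Si](C)(C)OC1=C(C)[C@@H](C(C)(C)[C@@H](O[Si](C)(C)C(C)(C)C)C=C)C[C@@H](/C(C)=C/COCc2ccc(OC)cc2)O1 | intermediate
24 | trimethylsilyl ester of 25 (not isolated) | COc1ccc(COC[C@H]2C(C)=CC[C@H](C(C)(C)[C@@H](O[Si](C)(C)C(C)(C)C)C=C)[C@@]2(C)C(=O)O[Si](C)(C)C)cc1 | intermediate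
25 | (1R,2S,6R)-6-[(S)-3-(tert-butyldimethylsilyloxy)-2-methylpent-4-en-2-yl]-2-[(4-methoxybenzyloxy)methyl]-1,3-dimethylcyclohex-3-ene-1-carboxylic acid (C10 methyl cis to the C5 side chain and trans to the C9 CH2O group) | COc1ccc(COC[C@H]2C(C)=CC[C@H](C(C)(C)[C@@H](O[Si](C)(C)C(C)(C)C)C=C)[C@@]2(C)C(=O)O)cc1 | intermediate
26 | [(1R,2S,6S)-6-[(S)-3-(tert-butyldimethylsilyloxy)-2-methylpent-4-en-2-yl]-2-[(4-methoxybenzyloxy)methyl]-1,3-dimethylcyclohex-3-en-1-yl]methanol | COc1ccc(COC[C@H]2C(C)=CC[C@H](C(C)(C)[C@@H](O[Si](C)(C)C(C)(C)C)C=C)[C@@]2(C)CO)cc1 | intermediate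
27 | (1R,2S,6R)-6-[(S)-3-(tert-butyldimethylsilyloxy)-2-methylpent-4-en-2-yl]-2-[(4-methoxybenzyloxy)methyl]-1,3-dimethylcyclohex-3-ene-1-carbaldehyde | COc1ccc(COC[C@H]2C(C)=CC[C@H](C(C)(C)[C@@H](O[Si](C)(C)C(C)(C)C)C=C)[C@@]2(C)C=O)cc1 | intermediate
28 | (4S,5R,6S)-4-[(S)-3-(tert-butyldimethylsilyloxy)-2-methylpent-4-en-2-yl]-6-[(4-methoxybenzyloxy)methyl]-1,5-dimethyl-5-vinylcyclohex-1-ene | COc1ccc(COC[C@H]2C(C)=CC[C@H](C(C)(C)[C@@H](O[Si](C)(C)C(C)(C)C)C=C)[C@@]2(C)C=C)cc1 | intermediate
29 | (1S,4aS,6S,8aR)-6-(tert-butyldimethylsilyloxy)-1-[(4-methoxybenzyloxy)methyl]-2,5,5,8a-tetramethyl-1,4,4a,5,6,8a-hexahydronaphthalene | COc1ccc(COC[C@H]2C(C)=CC[C@@H]3C(C)(C)[C@@H](O[Si](C)(C)C(C)(C)C)C=C[C@]32C)cc1 | intermediate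
30 | (1S,4aS,6S,8aR)-6-(tert-butyldimethylsilyloxy)-1-[(4-methoxybenzyloxy)methyl]-2,5,5,8a-tetramethyl-1,4,4a,5,6,7,8,8a-octahydronaphthalene | COc1ccc(COC[C@H]2C(C)=CC[C@@H]3C(C)(C)[C@@H](O[Si](C)(C)C(C)(C)C)CC[C@]32C)cc1 | intermediate
31 | [(1S,4aS,6S,8aR)-6-(tert-butyldimethylsilyloxy)-2,5,5,8a-tetramethyl-1,4,4a,5,6,7,8,8a-octahydronaphthalen-1-yl]methanol | OC[C@H]1C(C)=CC[C@@H]2C(C)(C)[C@@H](O[Si](C)(C)C(C)(C)C)CC[C@]21C | intermediate
32 | scopoletin, 7-hydroxy-6-methoxy-2H-chromen-2-one | COc1cc2ccc(=O)oc2cc1O | starting material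
33 | 7-{[(1S,4aS,6S,8aR)-6-(tert-butyldimethylsilyloxy)-2,5,5,8a-tetramethyl-1,4,4a,5,6,7,8,8a-octahydronaphthalen-1-yl]methoxy}-6-methoxy-2H-chromen-2-one | COc1cc2ccc(=O)oc2cc1OC[C@H]1C(C)=CC[C@@H]2C(C)(C)[C@@H](O[Si](C)(C)C(C)(C)C)CC[C@]21C | intermediate
34 | CNP0218138.1, 7-{[(1S,4aS,6S,8aR)-6-hydroxy-2,5,5,8a-tetramethyl-1,4,4a,5,6,7,8,8a-octahydronaphthalen-1-yl]methoxy}-6-methoxy-2H-chromen-2-one | COc1cc2ccc(=O)oc2cc1OC[C@H]1C(C)=CC[C@@H]2C(C)(C)[C@@H](O)CC[C@]21C | target

Total step count: 23. Longest linear sequence: 20 steps (steps 1–6, then 10–23); steps 7–9 make the enal that joins at step 10.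

Steps most likely to fail

Step 15 (key step). Enolisation and O-silylation at the fully substituted C10 may be slow, and in the boat the C5 tert-alkyl group lies close to the forming C9–C10 bond, so hydrolysis or decomposition of the ketene acetal could outrun the rearrangement.

Step 10. Facial selectivity in the addition to the enal may be insufficient, or of the opposite sense, giving mixtures of C7 epimers.

Step 12. Base-induced β-elimination of the phosphonoacetate through the ketone enolate may compete with the slow addition of the phosphonate anion to the neopentyl-type ketone. The fallback closes the ring by an intramolecular Reformatsky reaction at low temperature and dehydrates afterwards. It sets out from aldol 15: BrCH2COBr and pyridine in CH2Cl2 at 0 °C give the bromoacetate F1. SmI2 in THF at −78 °C should close the β-hydroxy δ-lactone F2. Dehydration of the tertiary alcohol (SOCl2, pyridine, then DBU to bring the double bond into conjugation) comes back to the route at unsaturated lactone 18.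

Further compounds
F1 | step 12 | 7-O-bromoacetyl ester of 15 | C=C[C@H](O[Si](C)(C)C(C)(C)C)C(C)(C)C(=O)C[C@H](OC(=O)CBr)/C(C)=C/COCc1ccc(OC)cc1
F2 | step 12 | (6S)-4-hydroxy-4-[(S)-3-(tert-butyldimethylsilyloxy)-2-methylpent-4-en-2-yl]-6-[(E)-4-(4-methoxybenzyloxy)but-2-en-2-yl]tetrahydro-2H-pyran-2-one (carbinol configuration not defined) | O=C1CC(O)(C(C)(C)[C@@H](O[Si](C)(C)C(C)(C)C)C=C)C[C@@H](/C(C)=C/COCc2ccc(OC)cc2)O1
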